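**Retrosynthetic overview**

1. No ring is built: ring A comes from (S)-carvone and ring B from (1S,2S,4R)-limonene-1,2-diol; ring B is finished first, and ring A is finished on the coupled skeleton.
2. Avoided first choice: HOBr (NBS/H2O) addition to a limonene-type alkene plus stepwise allylation. Anti addition can only give Br/OH trans, whereas ring B of the target has Br, OH and the side chain all cis (Br equatorial, OH axial).
3. Key step, ring B: the C–Br bond is made by SN2 opening of a trans-fused cyclic sulfate with bromide (inversion at the secondary carbon, tertiary C–O kept). The side chain is carried as an acetyl group so that its ring carbon is under thermodynamic control.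
4. Key step, ring A and union: in one flask, carvone epoxide is masked as its enolate, the epoxide is opened by hydride (tertiary carbinol), and the resulting dianion is allylated with the ring B allyl chloride (inter-ring C–C bond, trans to isopropenyl).
5. Last disconnection: the secondary carbinol of ring A, by hydroxyl-directed reduction of the alpha-hydroxy ketone.

Assumption: the target is taken exactly as drawn, (1S,2S,3R,4S) in the diol ring (ring A) and (1R,3R,4S) in the bromohydrin ring (ring B), and (S)-carvone and (1S,2S,4R)-limonene-1,2-diol are treated as commercial single enantiomers.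

**Route**

Step 1
Reactants: 1 (S)-(+)-carvone
Product: 2 (1S,4S,6S)-1-methyl-4-(prop-1-en-2-yl)-7-oxabicyclo[4.1.0]heptan-2-one (trans-carvone epoxide)
Conditions: 30% aq H2O2, NaOH (0.3 equiv), MeOH, 0 °C
Reagents that add atoms: hydrogen peroxide, OO
Why: Weitz–Scheffer nucleophilic epoxidation is specific for the enone, and conjugate attack of hydroperoxide anti to the isopropenyl group places the epoxide oxygen trans to it, which sets the tertiary C–O centre of ring A (1S) and leaves the carvone centre (4S) untouched.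

Step 2
Reactants: 3 (1S,2S,4R)-1-methyl-4-(prop-1-en-2-yl)cyclohexane-1,2-diol (limonene-1,2-diol, trans-diaxial)
Product: 4 1-[(1R,3S,4S)-3,4-dihydroxy-4-methylcyclohexyl]ethan-1-one
Conditions: O3, CH2Cl2/MeOH, −78 °C; then Me2S, −78 °C → rt
Reagents that add atoms: ozone, [O-][O+]=O
Why: Ozonolysis with reductive work-up cleaves the only alkene to a methyl ketone without touching the three stereocentres, so the later ruthenium oxidation meets no alkene and the ring carbon bearing the side chain becomes epimerisable (thermodynamic control, acetyl equatorial).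

Step 3
Reactants: 4 1-[(1R,3S,4S)-3,4-dihydroxy-4-methylcyclohexyl]ethan-1-one
Product: 6 (3aS,5R,7aS)-5-acetyl-7a-methylhexahydro-1,3,2-benzodioxathiole 2,2-dioxide, via cyclic sulfite 5 (not isolated)
Conditions: SOCl2, Et3N, CH2Cl2, 0 °C; then RuCl3·3H2O (1 mol %), NaIO4, MeCN/H2O, 0 °C
Reagents that add atoms: thionyl chloride, ClS(Cl)=O; sodium periodate, [Na+].[O-]I(=O)(=O)=O
Why: Gao–Sharpless cyclic sulfate formation (sulfite formation, then oxidation by ruthenium tetroxide made in situ) involves only O–S bond making, so both carbinol centres are retained, the trans-fused five-membered ring closing from the diequatorial chair reached by ring flip.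

Step 4
Reactants: 6 (3aS,5R,7aS)-5-acetyl-7a-methylhexahydro-1,3,2-benzodioxathiole 2,2-dioxide
Product: 8 1-[(1R,3R,4S)-3-bromo-4-hydroxy-4-methylcyclohexyl]ethan-1-one, via lithium bromoalkyl sulfate 7 (not isolated)
Conditions: LiBr (3 equiv), THF, 50 °C; then H2SO4 (cat), H2O (2 equiv), THF, rt
Reagents that add atoms: lithium bromide, [Li+].[Br-]
Why: SN2 ring opening of the cyclic sulfate by bromide occurs at the secondary carbon with inversion (backside attack is impossible at the tertiary carbon), which puts Br cis to the untouched tertiary C–O bond and gives the R configuration at C–Br, and acid-catalysed hydrolysis of the sulfate monoester by S–O cleavage frees the alcohol with retention while the enolisable acetyl-bearing carbon rests equatorial, cis to Br and OH.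

Step 5
Reactants: 8 1-[(1R,3R,4S)-3-bromo-4-hydroxy-4-methylcyclohexyl]ethan-1-one
Product: 9 1-[(1R,3R,4S)-3-bromo-4-methyl-4-(trimethylsilyloxy)cyclohexyl]ethan-1-one
Conditions: N-(trimethylsilyl)imidazole, CH2Cl2, rt
Reagents that add atoms: N-(trimethylsilyl)imidazole, C[Si](C)(C)n1ccnc1
Why: O-Silylation with the neutral silyl donor protects the tertiary alcohol (no stereocentre involved) against alkoxide chemistry in steps 6 and 8 and against cineole-type chloroetherification onto the cis-disposed propenyl group in step 7.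

Step 6
Reactants: 9 1-[(1R,3R,4S)-3-bromo-4-methyl-4-(trimethylsilyloxy)cyclohexyl]ethan-1-one
Product: 10 {[(1S,2R,4R)-2-bromo-1-methyl-4-(prop-1-en-2-yl)cyclohexyl]oxy}trimethylsilane
Conditions: Ph3PCH3Br, n-BuLi, THF, 0 °C; then 9, −78 °C → rt
Reagents that add atoms: methyltriphenylphosphonium bromide, C[P+](c1ccccc1)(c1ccccc1)c1ccccc1.[Br-]
Why: Wittig methylenation converts the methyl ketone into the 2-propenyl group, the equatorial bromide has no antiperiplanar hydrogen for E2 and any enolisation next to the ketone returns the same equatorial epimer, so all three centres are kept.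

Step 7
Reactants: 10 {[(1S,2R,4R)-2-bromo-1-methyl-4-(prop-1-en-2-yl)cyclohexyl]oxy}trimethylsilane
Product: 11 {[(1S,2R,4R)-2-bromo-4-(3-chloroprop-1-en-2-yl)-1-methylcyclohexyl]oxy}trimethylsilane
Conditions: Ca(OCl)2, CO2 (solid), CH2Cl2/H2O, 0 °C
Reagents that add atoms: calcium hypochlorite, [Ca+2].[O-]Cl.[O-]Cl
Why: Ene-type allylic chlorination by hypochlorous acid (Hegde–Wolinsky conditions) removes a methyl hydrogen of the isopropenyl group with shift of the double bond, giving the 2-substituted allyl chloride and leaving the ring stereocentres untouched.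

Step 8
Reactants: 2 trans-carvone epoxide; 11 {[(1S,2R,4R)-2-bromo-4-(3-chloroprop-1-en-2-yl)-1-methylcyclohexyl]oxy}trimethylsilane
Product: 14 (2S,5S,6R)-6-{2-[(1R,3R,4S)-3-bromo-4-methyl-4-(trimethylsilyloxy)cyclohexyl]prop-2-en-1-yl}-2-hydroxy-2-methyl-5-(prop-1-en-2-yl)cyclohexan-1-one, via lithium enolate 12 (not isolated), via dilithium alkoxide enolate 13 (not isolated)
Conditions: 2 (1.3 equiv), LiN(iPr)2 (1.35 equiv), THF, −78 °C; LiBHEt3 (1.3 equiv), −78 → 0 °C; then 11 (1.0 equiv), Bu4NI (10 mol %), DMPU, −78 → −10 °C; aq NH4Cl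
Reagents that add atoms: none
Why: Proposed new method: the ketone is masked in the flask as its only possible enolate (the other alpha carbon is the quaternary epoxide carbon), LiBHEt3 then opens the trisubstituted epoxide by SN2 hydride attack at the less hindered CH carbon so that the tertiary C–O bond set in step 1 is retained, and the resulting dianion is C-allylated by 11 on the face anti to the adjacent isopropenyl group (trans relationship, 6R), the closest known reaction types being hydride reductions run on ketones protected in situ as enolates, LiBHEt3 opening of 1-methylcyclohexene oxides to tertiary alcohols and the trans-selective allylation of the kinetic enolate of carvone.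

Step 9
Reactants: 14 (2S,5S,6R)-6-{2-[(1R,3R,4S)-3-bromo-4-methyl-4-(trimethylsilyloxy)cyclohexyl]prop-2-en-1-yl}-2-hydroxy-2-methyl-5-(prop-1-en-2-yl)cyclohexan-1-one
Product: 16 target CNP0422107.2 (1S,2S,3R,4S)-3-{2-[(1R,3R,4S)-3-bromo-4-hydroxy-4-methylcyclohexyl]prop-2-en-1-yl}-1-methyl-4-(prop-1-en-2-yl)cyclohexane-1,2-diol, via silylated diol 15 (not isolated)
Conditions: Me4NBH(OAc)3 (5 equiv), MeCN/AcOH (1:1), −20 °C → rt; then citric acid, MeOH/H2O, rt
Reagents that add atoms: none
Why: Evans–Saksena hydroxyl-directed reduction: after ligand exchange at boron the tertiary alkoxyborohydride delivers hydride within the molecule to its own (also the axial) face of the ketone, the opposite face being shielded by the axial methyl group, giving the trans diequatorial 1,2-diol (2S), and mild aqueous acid then cleaves the tertiary trimethylsilyl ether.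

**Compound list**

1 | (S)-(+)-carvone, (5S)-2-methyl-5-(prop-1-en-2-yl)cyclohex-2-en-1-one | CC1=CC[C@@H](CC1=O)C(C)=C | starting material
2 | trans-carvone epoxide, (1S,4S,6S)-1-methyl-4-(prop-1-en-2-yl)-7-oxabicyclo[4.1.0]heptan-2-one | O=C1C[C@@H](C(C)=C)C[C@@H]2O[C@]12C | intermediate
3 | (1S,2S,4R)-limonene-1,2-diol, (1S,2S,4R)-1-methyl-4-(prop-1-en-2-yl)cyclohexane-1,2-diol | CC(=C)[C@@H]1CC[C@](C)(O)[C@@H](O)C1 | starting material
4 | keto diol, 1-[(1R,3S,4S)-3,4-dihydroxy-4-methylcyclohexyl]ethan-1-one | CC(=O)[C@@H]1CC[C@](C)(O)[C@@H](O)C1 | intermediate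
5 | cyclic sulfite of 4, (3aS,5R,7aS)-5-acetyl-7a-methylhexahydro-1,3,2-benzodioxathiole 2-oxide (both epimers at sulfur) | CC(=O)[C@@H]1CC[C@](C)(OS(=O)O2)[C@@H]2C1 | intermediate
6 | trans-fused cyclic sulfate of 4, (3aS,5R,7aS)-5-acetyl-7a-methylhexahydro-1,3,2-benzodioxathiole 2,2-dioxide | CC(=O)[C@@H]1CC[C@](C)(OS(=O)(=O)O2)[C@@H]2C1 | intermediate
7 | lithium (1S,2R,4R)-4-acetyl-2-bromo-1-methylcyclohexyl sulfate | CC(=O)[C@@H]1CC[C@](C)(OS(=O)(=O)[O-])[C@H](Br)C1.[Li+] | intermediate
8 | syn-bromohydrin ketone, 1-[(1R,3R,4S)-3-bromo-4-hydroxy-4-methylcyclohexyl]ethan-1-one | CC(=O)[C@@H]1CC[C@](C)(O)[C@H](Br)C1 | intermediate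
9 | silyl ether of 8, 1-[(1R,3R,4S)-3-bromo-4-methyl-4-(trimethylsilyloxy)cyclohexyl]ethan-1-one | CC(=O)[C@@H]1CC[C@](C)(O[Si](C)(C)C)[C@H](Br)C1 | intermediate
10 | {[(1S,2R,4R)-2-bromo-1-methyl-4-(prop-1-en-2-yl)cyclohexyl]oxy}trimethylsilane | CC(=C)[C@@H]1CC[C@](C)(O[Si](C)(C)C)[C@H](Br)C1 | intermediate
11 | ring B allyl chloride, {[(1S,2R,4R)-2-bromo-4-(3-chloroprop-1-en-2-yl)-1-methylcyclohexyl]oxy}trimethylsilane | ClCC(=C)[C@@H]1CC[C@](C)(O[Si](C)(C)C)[C@H](Br)C1 | intermediate
12 | lithium enolate of 2 (deprotonated at the CH2 next to the ketone, epoxide intact) | [Li+].[O-]C1=C[C@@H](C(C)=C)C[C@@H]2O[C@]12C | intermediate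
13 | dilithium salt of (2S,5S)-2-hydroxy-2-methyl-5-(prop-1-en-2-yl)cyclohexan-1-one (ketone enolate plus tertiary alkoxide) | [Li+].[Li+].[O-]C1=C[C@@H](C(C)=C)CC[C@]1(C)[O-] | intermediate
14 | (2S,5S,6R)-6-{2-[(1R,3R,4S)-3-bromo-4-methyl-4-(trimethylsilyloxy)cyclohexyl]prop-2-en-1-yl}-2-hydroxy-2-methyl-5-(prop-1-en-2-yl)cyclohexan-1-one | C=C(C[C@@H]1[C@@H](C(=C)C)CC[C@](C)(O)C1=O)[C@@H]1CC[C@](C)(O[Si](C)(C)C)[C@H](Br)C1 | intermediate
15 | (1S,2S,3R,4S)-3-{2-[(1R,3R,4S)-3-bromo-4-methyl-4-(trimethylsilyloxy)cyclohexyl]prop-2-en-1-yl}-1-methyl-4-(prop-1-en-2-yl)cyclohexane-1,2-diol | C=C(C[C@@H]1[C@@H](C(=C)C)CC[C@](C)(O)[C@H]1O)[C@@H]1CC[C@](C)(O[Si](C)(C)C)[C@H](Br)C1 | intermediate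
16 | CNP0422107.2, (1S,2S,3R,4S)-3-{2-[(1R,3R,4S)-3-bromo-4-hydroxy-4-methylcyclohexyl]prop-2-en-1-yl}-1-methyl-4-(prop-1-en-2-yl)cyclohexane-1,2-diol | C=C(C[C@@H]1[C@@H](C(=C)C)CC[C@](C)(O)[C@H]1O)[C@@H]1CC[C@](C)(O)[C@H](Br)C1 | target

**Step count and risks**

Total step count: 9. Longest linear sequence: 8 steps (3 → 16, steps 2 to 9); the ring A branch 1 → 2 is one step.

Steps most likely to fail:

Step 8 (the new one-flask sequence). The enolate-bearing epoxide may be too electron-rich for clean hydride opening, or left-over LiBHEt3 may reduce 11. The fallback sets out from 2 and comes back at 14. Reduce 2 with LiAlH4 (THF, 0 °C → reflux; ketone reduced, epoxide opened at the CH carbon) to (1S,4S)-1-methyl-4-(prop-1-en-2-yl)cyclohexane-1,2-diol F1, whose mixture at the secondary carbinol does not matter. Oxidise the secondary alcohol with SO3·pyridine, DMSO and iPr2NEt to (2S,5S)-2-hydroxy-2-methyl-5-(prop-1-en-2-yl)cyclohexan-1-one F2. Form its dianion with LiN(iPr)2 (2.2 equiv, THF, −78 °C) and alkylate it with 11 under the conditions of step 8, which gives 14.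

Step 4 (and with it the ring closure of step 3). In 6 the acetyl group is axial on the face from which bromide must arrive, and the tertiary sulfate may ionise or eliminate instead. The fallback sets out from 4 and comes back at 8. Equilibrate 4 with K2CO3 in MeOH and separate the epimer at the acetyl-bearing carbon, 1-[(1S,3S,4S)-3,4-dihydroxy-4-methylcyclohexyl]ethan-1-one F3 (unchanged 4 is recycled). Its trans-diol is diequatorial with the acetyl group equatorial, so SO2Cl2 and Et3N at −78 °C give the cyclic sulfate (3aS,5S,7aS)-5-acetyl-7a-methylhexahydro-1,3,2-benzodioxathiole 2,2-dioxide F4 without any ring flip. LiBr opens it by unhindered axial attack to lithium (1S,2R,4S)-4-acetyl-2-bromo-1-methylcyclohexyl sulfate F5. Aqueous H2SO4 in THF hydrolyses this to 1-[(1S,3R,4S)-3-bromo-4-hydroxy-4-methylcyclohexyl]ethan-1-one F6 (Br and CH3 axial). Longer exposure to the same acid epimerises the acetyl-bearing carbon to the isomer with Br, CH3 and acetyl all equatorial, which is 8.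

Step 7. Partial loss of the silyl ether in the aqueous medium would open the way to chloroetherification, and abstraction of the ring methine hydrogen would give the wrong alkene. The fallback sets out from 10 and comes back at 11. Allylic oxidation with SeO2 (cat) and t-BuOOH in CH2Cl2 gives 2-[(1R,3R,4S)-3-bromo-4-methyl-4-(trimethylsilyloxy)cyclohexyl]prop-2-en-1-ol F7. MsCl and Et3N convert it into 2-[(1R,3R,4S)-3-bromo-4-methyl-4-(trimethylsilyloxy)cyclohexyl]prop-2-en-1-yl methanesulfonate F8. LiCl in THF displaces the sulfonate to give 11.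

**Further compounds**

F1 | step 8 | (1S,4S)-1-methyl-4-(prop-1-en-2-yl)cyclohexane-1,2-diol (both epimers at C2) | OC1C[C@@H](C(C)=C)CC[C@]1(C)O
F2 | step 8 | (2S,5S)-2-hydroxy-2-methyl-5-(prop-1-en-2-yl)cyclohexan-1-one | O=C1C[C@@H](C(C)=C)CC[C@]1(C)O
F3 | step 4 | 1-[(1S,3S,4S)-3,4-dihydroxy-4-methylcyclohexyl]ethan-1-one | CC(=O)[C@H]1CC[C@](C)(O)[C@@H](O)C1
F4 | step 4 | (3aS,5S,7aS)-5-acetyl-7a-methylhexahydro-1,3,2-benzodioxathiole 2,2-dioxide | CC(=O)[C@H]1CC[C@](C)(OS(=O)(=O)O2)[C@@H]2C1
F5 | step 4 | lithium (1S,2R,4S)-4-acetyl-2-bromo-1-methylcyclohexyl sulfate | CC(=O)[C@H]1CC[C@](C)(OS(=O)(=O)[O-])[C@H](Br)C1.[Li+]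
F6 | step 4 | 1-[(1S,3R,4S)-3-bromo-4-hydroxy-4-methylcyclohexyl]ethan-1-one | CC(=O)[C@H]1CC[C@](C)(O)[C@H](Br)C1
F7 | step 7 | 2-[(1R,3R,4S)-3-bromo-4-methyl-4-(trimethylsilyloxy)cyclohexyl]prop-2-en-1-ol | OCC(=C)[C@@H]1CC[C@](C)(O[Si](C)(C)C)[C@H](Br)C1
F8 | step 7 | 2-[(1R,3R,4S)-3-bromo-4-methyl-4-(trimethylsilyloxy)cyclohexyl]prop-2-en-1-yl methanesulfonate | CS(=O)(=O)OCC(=C)[C@@H]1CC[C@](C)(O[Si](C)(C)C)[C@H](Br)C1
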